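Readings and results were generated by integration on assumed constants; noise was put on by code.

The green run, with 0.055 M of coupling partner, shows 60% product at 4.00 d, and the red run, with 0.087 M, shows 71% at 3.00 d. The next flask cuts the coupling partner to 0.0396 M, and you must decide whether to change its catalyst charge as well.

| flask | substrate | coupling partner | free catalyst | impurity | remark |
|---|---|---|---|---|---|
| green | 0.036 M | 0.055 M | 72 µM | 8.6 µM | run made earlier |
| red | 0.036 M | 0.087 M | 72 µM | 8.6 µM | run made earlier |
| flask | 0.036 M | 0.0396 M | 72 µM | 8.6 µM |  |

| run | time / d | product / % | substrate / % |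
|---|---|---|---|
| green | 4.00 | 60 | 40 |
| green | 8.00 | 84 | 14 |
| green | 12.0 | 88 | 11 |
| green | 15.0 | 91 | 7 |
| green | 20.0 | 90 | 10 |
| green | 25.0 | 96 | 12 |
| red | 2.08 | 58 | 47 |
| red | 3.00 | 71 | 30 |
| red | 5.00 | 89 | 4 |
| red | 8.00 | 98 | 3 |
| red | 15.0 | 96 | 0 |
| red | 25.0 | 97 | 1 |

(scatter of a reading: 2 percentage points)

- the analysis behind the earlier runs scatters by 2 percentage points, standard deviation
- steps under discussion: catalyst intermediate B <-> free catalyst + product; coupling partner + catalyst intermediate A <-> catalyst intermediate B; coupling partner <-> dormant form; substrate + free catalyst <-> catalyst intermediate A; free catalyst + impurity -> spent catalyst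
- no earlier run changes the charge of free catalyst; that part of a forecast is a guess

- apparent order in free catalyst when 5.0% of the substrate are converted (percent change of the rate of making product for one percent more free catalyst charged)

Neither earlier run changes the free catalyst, so the decision rests on my own reckoning. Take the plain cycle as the zero of the scale: each step carries one catalyst-containing species, which gives an order of 1 in free catalyst. The impurity removes catalyst one for one, so define the poison factor 1.14: the catalyst charged over the catalyst charged minus the impurity charged. For this cycle it is the order once the impurity has been consumed, and before that the order lies between 1 and this factor. I commit to a value near the factor. On this reckoning a percent more catalyst gives at least a percent more rate, so the order gives you no reason to hold the charge at 72 µM.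

The forecast gives 1.1, on the ground that “scavenging is probably fast”.

The flask gives 1.1.

    catalyst intermediate B ⇌ free catalyst + product (K = 0.0120 M, k = 0.0420 s⁻¹)
    coupling partner + catalyst intermediate A ⇌ catalyst intermediate B (K = 34.0 M⁻¹, k = 0.0570 M⁻¹ s⁻¹)
    coupling partner ⇌ dormant form (K = 1.10, k = 1.60 × 10⁻⁴ s⁻¹)
    substrate + free catalyst ⇌ catalyst intermediate A (K = 2600 M⁻¹, k = 2.00 M⁻¹ s⁻¹)
    free catalyst + impurity → spent catalyst (k = 56.0 M⁻¹ s⁻¹)

In the flask, spent catalyst stands at 10.8% of the catalyst at 0.277 d, when 5.0% of the substrate is converted. That is less than the ceiling of 11.9% set by the poison factor 1.14, and it amounts to 90.6% of that ceiling. The capture ends long before the conversion does: at 2.00 d the flask holds impurity at 0% of its charge and spent catalyst at 11.9%, while substrate still stands at 73.8% and catalyst intermediate A, the resting state, at 82.4% of the catalyst.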